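**Retrosynthetic overview**

1. The target comes from a (Z)-selective Wittig bromomethylenation of the C9 ketone of a spiro enone (last step).
2. The spiro enone comes from the ring A bromo aldehyde (formyl on C6, both C6 epimers) and methyl vinyl ketone by a chiral-primary-amine Michael–aldol annulation: C6–C11 first, then C7=C8. Ring B is formed second.
3. Feature used, with ring A numbered C1(=CH2)–C2–C3–C4(Br)–C5(Me2)–C6 and ring B C6–C7=C8–C9(=CHBr)–C10–C11: the spiro atom C6 bears C7, which can be a formyl carbon. The C6–H of that aldehyde is epimerizable, so C6 can be made quaternary while ring B is built on it.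
4. The bromo aldehyde comes from an ester whose ring A (formed first) arises by a stereospecific bromonium-initiated, allylsilane-terminated cyclization of an open-chain β-bromo mesylate. The C4–Br configuration derives from an oxirane, and the silyl group fixes C1=CH2.
5. The open chain comes from HBr opening of an (S)-oxirane, made by Shi epoxidation of an allylsilane dienoate from methyl acetoacetate and prenyl bromide.

Key step: step 9

Remark on the chemistry: the cyclized ester and the aldehyde made from it are carried as mixtures of epimers at the carbon that becomes C6, because the key step erases that centre. The target numbering above is used in the discussion; compound names use their own locants.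

**Step 1**
Reactants: 1 methyl acetoacetate (methyl 3-oxobutanoate); 2 prenyl bromide (1-bromo-3-methylbut-2-ene)
Product: 3 methyl 7-methyl-3-oxooct-6-enoate
Conditions: NaH, THF, 0 °C; n-BuLi, 0 °C; then 2, 0 °C → rt; aq. HCl
Reagents that add atoms: none
Why: Dianion γ-alkylation of a β-keto ester: the terminal, more nucleophilic carbanion of the acetoacetate dianion displaces the allylic bromide in an SN2 reaction, and no stereocentre is formed.

**Step 2**
Reactants: 3 methyl 7-methyl-3-oxooct-6-enoate
Product: 4 methyl (2Z)-3-[(diethoxyphosphoryl)oxy]-7-methylocta-2,6-dienoate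
Conditions: NaH, Et2O, 0 °C; ClP(O)(OEt)2, 0 °C → rt
Reagents that add atoms: diethyl chlorophosphate, CCOP(=O)(Cl)OCC
Why: O-Phosphorylation of the sodium-chelated enolate of the β-keto ester should give the enol phosphate with the phosphate oxygen cis to the ester (Z).

**Step 3**
Reactants: 4 methyl (2Z)-3-[(diethoxyphosphoryl)oxy]-7-methylocta-2,6-dienoate
Product: 5 methyl (2Z)-7-methyl-3-[(trimethylsilyl)methyl]octa-2,6-dienoate
Conditions: Me3SiCH2MgCl, Ni(acac)2 (5 mol %), THF, 0 °C → rt; aq. NH4Cl
Reagents that add atoms: (trimethylsilyl)methylmagnesium chloride, C[Si](C)(C)C[Mg]Cl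
Why: Nickel-catalysed Kumada-type cross-coupling of the enol phosphate C–O bond proceeds with retention of alkene geometry, and the hindered silylmethyl Grignard reagent leaves the conjugated ester alone.

**Step 4**
Reactants: 5 methyl (2Z)-7-methyl-3-[(trimethylsilyl)methyl]octa-2,6-dienoate
Product: 6 methyl (2Z)-5-[(2S)-3,3-dimethyloxiran-2-yl]-3-[(trimethylsilyl)methyl]pent-2-enoate
Conditions: 1,2:4,5-di-O-isopropylidene-β-L-erythro-2,3-hexodiulo-2,6-pyranose (L-fructose-derived Shi ketone, 30 mol %), Oxone (2KHSO5·KHSO4·K2SO4), K2CO3, Bu4NHSO4, aq. Na2B4O7/Na2EDTA buffer, MeCN–CH2(OMe)2, 0 °C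
Reagents that add atoms: potassium peroxymonosulfate (active part of Oxone), OOS(=O)(=O)[O-].[K+]
Why: Shi asymmetric epoxidation: the chiral dioxirane should attack only the electron-rich trisubstituted prenyl alkene (the silyl-substituted enoate is electron-poor) through a spiro transition state, and the L-series ketone sets the oxirane CH as (S).

**Step 5**
Reactants: 6 methyl (2Z)-5-[(2S)-3,3-dimethyloxiran-2-yl]-3-[(trimethylsilyl)methyl]pent-2-enoate
Product: 7 methyl (2Z,6S)-7-bromo-6-hydroxy-7-methyl-3-[(trimethylsilyl)methyl]oct-2-enoate
Conditions: HBr (33 % in AcOH, 1.1 equiv), Et2O, −40 °C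
Reagents that add atoms: hydrogen bromide, Br
Why: Acid-promoted Markovnikov ring opening of a trisubstituted oxirane: bromide enters at the tertiary carbon and the bond from the secondary carbon to oxygen is not touched, so that carbon stays (S).

**Step 6**
Reactants: 7 methyl (2Z,6S)-7-bromo-6-hydroxy-7-methyl-3-[(trimethylsilyl)methyl]oct-2-enoate
Product: 8 methyl (2Z,6S)-7-bromo-6-(methanesulfonyloxy)-7-methyl-3-[(trimethylsilyl)methyl]oct-2-enoate
Conditions: MsCl, Et3N, CH2Cl2, −20 °C; used without chromatography
Reagents that add atoms: methanesulfonyl chloride, CS(=O)(=O)Cl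
Why: O-Sulfonylation of the secondary alcohol breaks no bond at the stereocentre, so its configuration is kept.

**Step 7**
Reactants: 8 methyl (2Z,6S)-7-bromo-6-(methanesulfonyloxy)-7-methyl-3-[(trimethylsilyl)methyl]oct-2-enoate
Product: 9 methyl (3R)-3-bromo-2,2-dimethyl-6-methylidenecyclohexane-1-carboxylate (epimers at C1, trans expected to prevail)
Conditions: (CF3)2CHOH, 2,6-lutidine (buffer), 0 °C → rt
Reagents that add atoms: none
Why: Neighbouring-group-assisted solvolysis in the ionizing, non-nucleophilic solvent lets the tertiary bromine displace the mesylate from the rear (inversion at that carbon) to give a configurationally defined bromonium ion, which the ester-bearing allylsilane carbon opens at the tertiary carbon in a chair-like cation–olefin cyclization with Hosomi–Sakurai-type termination; loss of the silyl group fixes the alkene as the exocyclic methylene and the C–Br carbon emerges (R).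

**Step 8**
Reactants: 9 methyl (3R)-3-bromo-2,2-dimethyl-6-methylidenecyclohexane-1-carboxylate
Product: 10 (3R)-3-bromo-2,2-dimethyl-6-methylidenecyclohexane-1-carbaldehyde (epimers at C1)
Conditions: i-Bu2AlH (1.1 equiv), CH2Cl2, −78 °C; aq. potassium sodium tartrate; used crude
Reagents that add atoms: none
Why: Partial ester reduction: the tetrahedral aluminium hemiacetal of this hindered ester should survive at −78 °C and collapse to the aldehyde only on work-up, while the alkyl bromide and the alkene are inert to the hydride.

**Step 9**
Reactants: 10 (3R)-3-bromo-2,2-dimethyl-6-methylidenecyclohexane-1-carbaldehyde (epimers at C1); 11 methyl vinyl ketone (but-3-en-2-one)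
Product: 13 (6S,8R)-8-bromo-7,7-dimethyl-11-methylidenespiro[5.5]undec-1-en-3-one, via keto aldehyde 12 (not isolated)
Conditions: 9-amino-9-deoxy-epi-quinine (20 mol %), PhCO2H (40 mol %), 11 (3 equiv, slow addition), toluene, 40 °C, then 70 °C
Reagents that add atoms: none
Why: Either C6 epimer of 10 condenses with the primary amine to the same N–H dienamine (N–C7=C6–C1=CH2), so C6 is erased; C6 then adds to the acid-activated enone 11 through a compact hydrogen-bond-relayed transition state to form C6–C11 (Michael adduct 12, free or as its imine), and the methyl ketone condenses with C7 and loses water to give the C7=C8 enone. The closest known reaction type is the primary-amine-catalysed asymmetric Robinson annulation of α-branched aldehydes with methyl vinyl ketone to 4,4-disubstituted cyclohexenones, together with the Michael addition of N–H enamines to enones that creates quaternary centres. Ring B closes by a 6-(enolexo)-exo-trig aldol condensation. The new stereocentre C6 is set by the cinchona amine, whose protonated quinuclidine delivers the enone to one face of the dienamine, and ring A should reinforce this, because bond formation anti to the axial C5 methyl group places C11 trans to the equatorial C4 bromine. The step needs attack by C6 (α) instead of attack by the exocyclic CH2 (γ) or [4+2] addition across C7 and CH2, and it needs the C1=CH2 bond to stay in place: the N–H relay reaches only the carbon next to C7, and the weak acid cocatalyst should keep C-protonation at CH2 slower than the Michael step.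

**Step 10**
Reactants: 13 (6S,8R)-8-bromo-7,7-dimethyl-11-methylidenespiro[5.5]undec-1-en-3-one
Product: 14 (3Z,6S,8R)-8-bromo-3-(bromomethylidene)-7,7-dimethyl-11-methylidenespiro[5.5]undec-1-ene (target)
Conditions: Ph3P(CH2Br)Br, NaN(SiMe3)2, THF, −78 °C; then 13, −78 °C → rt; chromatographic separation of the geometric isomers
Reagents that add atoms: (bromomethyl)triphenylphosphonium bromide, BrC[P+](c1ccccc1)(c1ccccc1)c1ccccc1.[Br-]
Why: Wittig olefination with (bromomethylidene)triphenylphosphorane adds 1,2 to the enone carbonyl, and the bromine is expected to settle on the side of the smaller flank, the vinylic C8–H, which is the (Z) geometry; no stereocentre is touched.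

**Compound list**

1 | methyl acetoacetate | CC(=O)CC(=O)OC | starting material
2 | prenyl bromide (1-bromo-3-methylbut-2-ene) | CC(C)=CCBr | starting material
3 | methyl 7-methyl-3-oxooct-6-enoate | CC(C)=CCCC(=O)CC(=O)OC | intermediate
4 | methyl (2Z)-3-[(diethoxyphosphoryl)oxy]-7-methylocta-2,6-dienoate | CC(C)=CCC/C(OP(=O)(OCC)OCC)=C/C(=O)OC | intermediate
5 | methyl (2Z)-7-methyl-3-[(trimethylsilyl)methyl]octa-2,6-dienoate | CC(C)=CCC/C(C[Si](C)(C)C)=C/C(=O)OC | intermediate
6 | methyl (2Z)-5-[(2S)-3,3-dimethyloxiran-2-yl]-3-[(trimethylsilyl)methyl]pent-2-enoate | CC1(C)O[C@H]1CC/C(C[Si](C)(C)C)=C/C(=O)OC | intermediate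
7 | methyl (2Z,6S)-7-bromo-6-hydroxy-7-methyl-3-[(trimethylsilyl)methyl]oct-2-enoate | CC(C)(Br)[C@@H](O)CC/C(C[Si](C)(C)C)=C/C(=O)OC | intermediate
8 | methyl (2Z,6S)-7-bromo-6-(methanesulfonyloxy)-7-methyl-3-[(trimethylsilyl)methyl]oct-2-enoate | CC(C)(Br)[C@@H](OS(C)(=O)=O)CC/C(C[Si](C)(C)C)=C/C(=O)OC | intermediate
9 | methyl (3R)-3-bromo-2,2-dimethyl-6-methylidenecyclohexane-1-carboxylate (C1 epimers) | C=C1CC[C@@H](Br)C(C)(C)C1C(=O)OC | intermediate
10 | (3R)-3-bromo-2,2-dimethyl-6-methylidenecyclohexane-1-carbaldehyde (C1 epimers) | C=C1CC[C@@H](Br)C(C)(C)C1C=O | intermediate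
11 | methyl vinyl ketone | CC(=O)C=C | starting material
12 | (1S,3R)-3-bromo-2,2-dimethyl-6-methylidene-1-(3-oxobutyl)cyclohexane-1-carbaldehyde (not isolated) | C=C1CC[C@@H](Br)C(C)(C)[C@]1(C=O)CCC(C)=O | intermediate
13 | (6S,8R)-8-bromo-7,7-dimethyl-11-methylidenespiro[5.5]undec-1-en-3-one | C=C1CC[C@@H](Br)C(C)(C)[C@@]12C=CC(=O)CC2 | intermediate
14 | (3Z,6S,8R)-8-bromo-3-(bromomethylidene)-7,7-dimethyl-11-methylidenespiro[5.5]undec-1-ene | C=C1CC[C@@H](Br)C(C)(C)[C@@]12C=C/C(=C\Br)CC2 | target

**Step count**

Total: 10 steps. Longest linear sequence: 10 steps (1 and 2 to 14).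

**Steps most likely to fail**

Step 9 (key step). The dienamine may react through its exocyclic CH2 terminus or as a cisoid diene in a [4+2] addition instead of through the hindered C6. The exocyclic alkene may migrate into the ring after C-protonation of the dienamine. Condensation of the neopentyl-type aldehyde with the bulky amine may be too slow, so that the enone polymerizes or alkylates the catalyst on nitrogen. Facial selectivity at C6 may be poor if catalyst and ring A are mismatched. Fallback, setting out from aldehyde 10: the potassium dienolate (KH, THF, 0 °C) is alkylated at C6 with 2-(2-iodoethyl)-2-methyl-1,3-dioxolane, the kinetic α-alkylation of an extended enolate, to give (1S,3R)-3-bromo-2,2-dimethyl-6-methylidene-1-[2-(2-methyl-1,3-dioxolan-2-yl)ethyl]cyclohexane-1-carbaldehyde F1 under substrate control (entry anti to the axial C5 methyl group). PPTS in wet acetone then removes the ketal to give keto aldehyde 12, and KOH in MeOH closes ring B. The fallback comes back to the route at 12 and reaches 13.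

Step 10. Geometric selectivity may be poor or may favour the (E) isomer, the enone may be enolized by the basic ylide, and the ylide may decompose before it adds. Fallback, setting out from enone 13: dibromo-olefination with CBr4 and P(Oi-Pr)3 (CH2Cl2, 0 °C → rt) gives (6S,8R)-8-bromo-3-(dibromomethylidene)-7,7-dimethyl-11-methylidenespiro[5.5]undec-1-ene F2. Hydrodebromination with Bu3SnH and catalytic Pd(PPh3)4 (zerovalent palladium; toluene, rt, dark, no radical initiator so that the alkyl bromide should survive) then removes the more accessible vinylic bromine. Oxidative addition takes the very bromine position that a sterically governed Wittig reaction fills, so the sense of geometric selectivity is inverted. The fallback returns to the route at 14.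

Step 7. The tertiary C–Br bond may ionize in place of the mesylate, the bromonium ion may lose a proton to an allylic bromide or be captured by solvent, and the allylsilane may be protodesilylated before ring closure. Fallback, setting out from epoxide 6: Ph3PBr2 (from Ph3P and Br2, CH2Cl2, 0 °C) replaces the oxirane oxygen by two bromines with inversion at the secondary carbon to give methyl (2Z,6R)-6,7-dibromo-7-methyl-3-[(trimethylsilyl)methyl]oct-2-enoate F3. In (CF3)2CHOH only the tertiary C–Br bond of this dibromide can ionize, with the secondary bromine bridging, and the same allylsilane-terminated cyclization follows. The fallback comes back to the route at 9.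

**Further compounds**

F1 | step 9 | (1S,3R)-3-bromo-2,2-dimethyl-6-methylidene-1-[2-(2-methyl-1,3-dioxolan-2-yl)ethyl]cyclohexane-1-carbaldehyde | C=C1CC[C@@H](Br)C(C)(C)[C@]1(C=O)CCC2(C)OCCO2
F2 | step 10 | (6S,8R)-8-bromo-3-(dibromomethylidene)-7,7-dimethyl-11-methylidenespiro[5.5]undec-1-ene | C=C1CC[C@@H](Br)C(C)(C)[C@@]12C=CC(=C(Br)Br)CC2
F3 | step 7 | methyl (2Z,6R)-6,7-dibromo-7-methyl-3-[(trimethylsilyl)methyl]oct-2-enoate | CC(C)(Br)[C@H](Br)CC/C(C[Si](C)(C)C)=C/C(=O)OC
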